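**Plan**

- Retrosynthesis: the benzoate ring is traced back to a cyclohexanone. Arene carbons C3, C4 and C5 (C-prenyl, C-OH, C-prenyl) are the α, carbonyl and α' carbons of a 4-oxocyclohexane-1-carboxylate, and each prenyl group sits at the oxidation level of 3-methylbut-2-enal condensed onto that ketone.
- Cuts, in order: the two exocyclic-to-endocyclic hydrogen shifts that aromatise the ring; then C3–C1' and C5–C1'' (C1', C1'' = benzylic carbons of the prenyl groups) by double aldol condensation; then the acyl–oxygen bond of the tertiary ester.
- Forward: no ring is formed. The six-membered carbocycle is bought as 4-oxocyclohexanecarboxylic acid, the terpinenyl ester is joined first, both side chains are attached in one flask, and the ring is aromatised last.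
- Stereochemistry: the only stereocentre (the quaternary C–O carbon) is bought with (R)-terpinen-4-ol and is acylated at oxygen, so its C–O bond is never broken. Its configuration is defined solely by the position of the ring alkene, so every step avoids acid and conditions that move trisubstituted alkenes.

Key step: step 3

Assumption: commercial (R)-terpinen-4-ol (the laevorotatory enantiomer) is taken to be of high enantiomeric purity; this would be checked before use, because nothing later in the route can raise it. "(R)-Terpinen-4-yl" below means (1R)-4-methyl-1-(propan-2-yl)cyclohex-3-en-1-yl.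

**Route**

Step 1
Reactants: 1 4-oxocyclohexane-1-carboxylic acid
Product: 2 4-oxocyclohexane-1-carbonyl chloride
Conditions: (COCl)2 (1.2 equiv), DMF (cat.), CH2Cl2, 0 °C → rt; evaporate, use crude
Reagents that add atoms: oxalyl chloride, ClC(=O)C(=O)Cl
Why: Acid chloride formation through the catalytic Vilsmeier-type chloroiminium salt is standard, leaves an unconjugated ketone untouched at room temperature and gives only gaseous by-products.

Step 2
Reactants: 3 (R)-terpinen-4-ol; 2 4-oxocyclohexane-1-carbonyl chloride
Product: 5 (R)-terpinen-4-yl 4-oxocyclohexane-1-carboxylate, via lithium (R)-terpinen-4-olate 4 (not isolated)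
Conditions: 3, n-BuLi (0.98 equiv), THF, −78 → 0 °C; solution added to 2 (1.2 equiv), THF, −78 → 0 °C; aq. NaHCO3 work-up
Reagents that add atoms: none
Why: O-acylation of a preformed lithium tert-alkoxide by an acid chloride is the established route to esters of hindered tertiary alcohols; inverse addition at −78 °C keeps the alkoxide from enolising the ketone, and acyl–oxygen bond formation leaves the stereocentre untouched.

Step 3
Reactants: 5 (R)-terpinen-4-yl 4-oxocyclohexane-1-carboxylate; 6 3-methylbut-2-enal (2.2 equiv in two portions)
Product: 10 (R)-terpinen-4-yl (3E,5E)-3,5-bis(3-methylbut-2-en-1-ylidene)-4-oxocyclohexane-1-carboxylate, via lithium mono-aldolate 7 (not isolated), via dilithium bis-aldolate 8 (not isolated), via bis-acetate 9 (not isolated)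
Conditions: LiN(SiMe3)2 (1.05 equiv), THF, −78 °C; 6 (1.0 equiv); LiN(SiMe3)2 (1.1 equiv), −78 °C; 6 (1.2 equiv); Ac2O (3 equiv), −78 → 0 °C; DBU (4 equiv), 0 °C → rt
Reagents that add atoms: none
Why: LiN(SiMe3)2 removes a ketone α-hydrogen and the lithium enolate adds 1,2 to the aldehyde carbon of 6 to give 7; a second enolisation at the remaining α-methylene and a second addition give 8, acetic anhydride traps both alkoxides as 9, and DBU expels acetate by E1cB so that the new C3–C1' and C5–C1'' bonds end up as the exocyclic double bonds of the cross-conjugated dienone 10. The closest known reaction types are the directed aldol addition of ketone lithium enolates to 3-methylbut-2-enal, the acetylation–elimination of β-hydroxy ketones and, for the overall change, the double Claisen–Schmidt condensation of cyclohexanones to 2,6-bis(ylidene) ketones. No ring closes and no new stereocentre is kept: the carbinol and α centres of 7 to 9 vanish on elimination, and the alkene geometry (expected E, side chain anti to the carbonyl) is immaterial because step 4 erases it. The step needs reaction at the ketone α-carbons in preference to the ester α-carbon, which the silylamide base should secure because the secondary ketone α-hydrogens are several pKa units more acidic and far more accessible than the tertiary C1–H of the hindered ester. It also needs cross- rather than self-condensation of the enolisable enal, which is secured by adding 6 only to preformed enolate at −78 °C so that it never meets free base, while its β,β-disubstitution blocks conjugate addition. The second deprotonation should go to C5 because C3 is by then tertiary and flanked by the alkoxide, and DBU is too weak to enolise the product through its side-chain methyl groups.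

Step 4
Reactants: 10 (R)-terpinen-4-yl (3E,5E)-3,5-bis(3-methylbut-2-en-1-ylidene)-4-oxocyclohexane-1-carboxylate
Product: 12 (R)-terpinen-4-yl 4-hydroxy-3,5-bis(3-methylbut-2-en-1-yl)benzoate, via 4H-cyclohexadienone tautomer 11 (not isolated)
Conditions: RuHCl(CO)(PPh3)3 (5 mol %), degassed toluene, 80 °C
Reagents that add atoms: none
Why: Proposed new method: the divalent ruthenium hydride should add across each s-cis exocyclic enone in the conjugate sense (hydride to C1', metal to the enolate carbon) and then lose a β-hydrogen from the adjacent ring methylene, a net 1,3-hydrogen shift that turns each ylidene into a prenyl group, after which dienone 11 enolises irreversibly to the phenol; the closest known reaction type is the rhodium-hydride-catalysed isomerisation of 2,6-bis(arylidene)cyclohexanones to 2,6-dibenzylphenols, extended here to dienylidene groups, with the disubstituted diene terminus and the trisubstituted alkenes of the product and of the terpinenyl ring expected to insert too slowly to compete.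

**Compound list**

1 | 4-oxocyclohexane-1-carboxylic acid | O=C1CCC(C(=O)O)CC1 | starting material
2 | 4-oxocyclohexane-1-carbonyl chloride | O=C1CCC(C(=O)Cl)CC1 | intermediate
3 | (R)-terpinen-4-ol, (1R)-4-methyl-1-(propan-2-yl)cyclohex-3-en-1-ol | O[C@@]1(C(C)C)CC=C(C)CC1 | starting material
4 | lithium (R)-terpinen-4-olate, formed in the flask | [Li+].[O-][C@@]1(C(C)C)CC=C(C)CC1 | intermediate
5 | (R)-terpinen-4-yl 4-oxocyclohexane-1-carboxylate | O=C1CCC(C(=O)O[C@@]2(C(C)C)CC=C(C)CC2)CC1 | intermediate
6 | 3-methylbut-2-enal | CC(C)=CC=O | starting material
7 | lithium mono-aldolate: (R)-terpinen-4-yl 3-(1-lithiooxy-3-methylbut-2-en-1-yl)-4-oxocyclohexane-1-carboxylate, diastereomer mixture, formed in the flask | [Li+].[O-]C(C=C(C)C)C1CC(C(=O)O[C@@]2(C(C)C)CC=C(C)CC2)CCC1=O | intermediate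
8 | dilithium bis-aldolate: (R)-terpinen-4-yl 3,5-bis(1-lithiooxy-3-methylbut-2-en-1-yl)-4-oxocyclohexane-1-carboxylate, diastereomer mixture, formed in the flask | [Li+].[Li+].[O-]C(C=C(C)C)C1CC(C(=O)O[C@@]2(C(C)C)CC=C(C)CC2)CC(C([O-])C=C(C)C)C1=O | intermediate
9 | bis-acetate: (R)-terpinen-4-yl 3,5-bis(1-acetoxy-3-methylbut-2-en-1-yl)-4-oxocyclohexane-1-carboxylate, diastereomer mixture, formed in the flask | CC(=O)OC(C=C(C)C)C1CC(C(=O)O[C@@]2(C(C)C)CC=C(C)CC2)CC(C(OC(C)=O)C=C(C)C)C1=O | intermediate
10 | (R)-terpinen-4-yl (3E,5E)-3,5-bis(3-methylbut-2-en-1-ylidene)-4-oxocyclohexane-1-carboxylate | O=C1/C(=C/C=C(C)C)CC(C(=O)O[C@@]2(C(C)C)CC=C(C)CC2)C/C1=C\C=C(C)C | intermediate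
11 | 4H-cyclohexadienone tautomer: (R)-terpinen-4-yl 3,5-bis(3-methylbut-2-en-1-yl)-4-oxocyclohexa-2,5-diene-1-carboxylate, formed in the flask | O=C1C(CC=C(C)C)=CC(C(=O)O[C@@]2(C(C)C)CC=C(C)CC2)C=C1CC=C(C)C | intermediate
12 | (R)-terpinen-4-yl 4-hydroxy-3,5-bis(3-methylbut-2-en-1-yl)benzoate (CNP0120997.1) | CC(C)=CCc1cc(C(=O)O[C@@]2(C(C)C)CC=C(C)CC2)cc(CC=C(C)C)c1O | target

**Step count**

Total steps: 4. Longest linear sequence: 4 steps (1 → 2 → 5 → 10 → 12).

**Steps most likely to fail**

1. Step 4 (proposed new method). Hydride may be delivered to the remote diene terminus, or re-add to the product, so that a side-chain double bond drifts into conjugation with the ring. The second shift may stall at a mono-isomerised enone. Migration of the terpinenyl ring alkene would erode enantiopurity, so the optical purity of 12 would be checked against 3. Fallback by known chemistry, setting out from 3 and returning at 12: the prenyl groups would be placed on a preformed arene. Alkoxide 4, made from 3 as in step 2, would be acylated with 4-acetoxybenzoyl chloride to (R)-terpinen-4-yl 4-acetoxybenzoate F1. The aryl acetate would be cleaved selectively (K2CO3, MeOH, 0 °C) to (R)-terpinen-4-yl 4-hydroxybenzoate F2. Ortho C-alkylation of its sodium phenoxide in toluene (NaH, 3-methylbut-2-enyl bromide) would give (R)-terpinen-4-yl 4-hydroxy-3-(3-methylbut-2-en-1-yl)benzoate F3, and a second round of the same alkylation would give 12.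

2. Step 3. Retro-aldol and proton transfer after the first addition may scramble the adducts, the second enolisation may be incomplete, and any free base would trigger self-condensation of the enal. Fallback, setting out from 5 and returning at 10: both α-carbons would first be activated as vinylogous amides, and the side chains then built by forming C1'–C2' instead of C3–C1'. Heating 5 with tert-butoxybis(dimethylamino)methane (toluene, 100 °C) would give (R)-terpinen-4-yl (3E,5E)-3,5-bis[(dimethylamino)methylidene]-4-oxocyclohexane-1-carboxylate F4. Conjugate addition of 2-methylprop-1-enylmagnesium bromide (THF, −40 → 0 °C) with loss of dimethylamine, the known enaminone-to-enone exchange, would then give 10.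

3. Step 2. The alkoxide may enolise the keto acid chloride (ketene and aldol oligomers) faster than it is acylated at its hindered oxygen, or the tertiary ester may ionise during work-up. Fallback, setting out from 3 and returning at 5: the ketone would be brought in masked, and the ring built onto the ester. Alkoxide 4 would be acylated with acryloyl chloride to (R)-terpinen-4-yl prop-2-enoate F5. Diels–Alder reaction with 2-(trimethylsilyloxy)buta-1,3-diene (toluene, 110 °C, "para" regiochemistry) would give (R)-terpinen-4-yl 4-(trimethylsilyloxy)cyclohex-3-ene-1-carboxylate F6. Cleavage of the silyl enol ether (K2CO3, MeOH, 0 °C) would give 5.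

**Further compounds**

F1 | step 4 | (R)-terpinen-4-yl 4-acetoxybenzoate | CC(=O)Oc1ccc(C(=O)O[C@@]2(C(C)C)CC=C(C)CC2)cc1
F2 | step 4 | (R)-terpinen-4-yl 4-hydroxybenzoate | Oc1ccc(C(=O)O[C@@]2(C(C)C)CC=C(C)CC2)cc1
F3 | step 4 | (R)-terpinen-4-yl 4-hydroxy-3-(3-methylbut-2-en-1-yl)benzoate | CC(C)=CCc1cc(C(=O)O[C@@]2(C(C)C)CC=C(C)CC2)ccc1O
F4 | step 3 | (R)-terpinen-4-yl (3E,5E)-3,5-bis[(dimethylamino)methylidene]-4-oxocyclohexane-1-carboxylate | O=C1/C(=C/N(C)C)CC(C(=O)O[C@@]2(C(C)C)CC=C(C)CC2)C/C1=C\N(C)C
F5 | step 2 | (R)-terpinen-4-yl prop-2-enoate | C=CC(=O)O[C@@]1(C(C)C)CC=C(C)CC1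
F6 | step 2 | (R)-terpinen-4-yl 4-(trimethylsilyloxy)cyclohex-3-ene-1-carboxylate (diastereomer mixture at ring C1) | C[Si](C)(C)OC1=CCC(C(=O)O[C@@]2(C(C)C)CC=C(C)CC2)CC1
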